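**Retrosynthetic overview**

- The strategy rests on the single stereocentre C4 of the 17-membered ring (N1 lactam nitrogen, C2 carbonyl, C3, C4 bearing the nonyl chain, N5, N9, N14). C4 is β to the C2 carbonyl and bonded to N5, so it is a β-amino amide carbon.
- Key disconnection C4–N5: the ring opens to a 3-oxododecanoyl amide of spermine whose far primary nitrogen condenses with the C4 ketone to a Z β-enamino lactam, which is hydrogenated enantioselectively in the same pot.
- The precursor comes from spermine: Boc on both secondary nitrogens, trityl on one primary nitrogen, and the other primary nitrogen acylated with the acylketene from decanoyl Meldrum's acid. Mild acid then removes the trityl group and gives the ammonium salt.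
- Only one ring is formed (step 8). Boc cleavage in step 9 gives the target.

Key step: step 8

Remark: the free amino β-keto amide would condense with itself on storage, so it is carried N-tritylated and released only as its trifluoroacetate salt just before ring closure. Spermine positions N1, N4, N9, N12 become ring atoms N1, N14, N9, N5, and the target is taken as the free base.

**Route**

Step 1
Reactants: 1 spermine
Product: 2 N1,N12-bis(trifluoroacetyl)spermine
Conditions: CF3CO2Et (2.05 equiv), MeOH, −78 °C → 0 °C
Reagents that add atoms: ethyl trifluoroacetate, CCOC(=O)C(F)(F)F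
Why: Aminolysis of the activated ester is much faster at the unhindered primary amines than at the secondary ones at low temperature, a standard chemoselective N-trifluoroacetylation of polyamines.

Step 2
Reactants: 2 N1,N12-bis(trifluoroacetyl)spermine
Product: 3 N4,N9-di-Boc-N1,N12-bis(trifluoroacetyl)spermine
Conditions: Boc2O (2.4 equiv), Et3N (cat.), CH2Cl2/MeOH, 0 °C → rt
Reagents that add atoms: di-tert-butyl dicarbonate, CC(C)(C)OC(=O)OC(=O)OC(C)(C)C
Why: Carbamate formation takes place at the only nucleophilic nitrogens left, the two secondary amines, since the trifluoroacetamide N–H groups are not acylated without a nucleophilic catalyst.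

Step 3
Reactants: 3 N4,N9-di-Boc-N1,N12-bis(trifluoroacetyl)spermine
Product: 4 N4,N9-di-Boc-spermine
Conditions: K2CO3 (5 equiv), MeOH/H2O (5:1), rt
Reagents that add atoms: none
Why: Trifluoroacetamides undergo mild basic solvolysis under which tert-butyl carbamates are inert, which frees both primary amines.

Step 4
Reactants: 4 N4,N9-di-Boc-spermine (3 equiv, excess recovered)
Product: 5 N4,N9-di-Boc-N12-tritylspermine
Conditions: TrCl (1 equiv, slow addition), Et3N, CH2Cl2, 0 °C; chromatography on Et3N-doped silica
Reagents that add atoms: trityl chloride, ClC(c1ccccc1)(c1ccccc1)c1ccccc1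
Why: N-Tritylation of a primary amine with the diamine in excess should favour the mono-trityl compound statistically, and the wide polarity gap between diamine, mono- and bis-trityl products allows separation and recycling of 4.

Step 5
Reactants: 6 decanoyl chloride; 7 Meldrum's acid
Product: 8 5-(1-hydroxydecylidene)-2,2-dimethyl-1,3-dioxane-4,6-dione (decanoyl Meldrum's acid, enol form)
Conditions: pyridine (2 equiv), CH2Cl2, 0 °C → rt; cold dilute HCl wash
Reagents that add atoms: none
Why: C-Acylation of the acidic methylene of Meldrum's acid by an acid chloride with pyridine is the standard entry to acyl Meldrum's acids.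

Step 6
Reactants: 5 N4,N9-di-Boc-N12-tritylspermine; 8 decanoyl Meldrum's acid
Product: 9 N1-(3-oxododecanoyl)-N4,N9-di-Boc-N12-tritylspermine
Conditions: Et3N (1.2 equiv), MeCN, rt then reflux
Reagents that add atoms: none
Why: On heating the acyl Meldrum's acid loses acetone and CO2 to give an acylketene that the primary amine traps as the β-keto amide (acylketene aminolysis), while the hindered trityl-bearing nitrogen does not react and Et3N buffers the acidic enol so the trityl group survives.

Step 7
Reactants: 9 N1-(3-oxododecanoyl)-N4,N9-di-Boc-N12-tritylspermine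
Product: 10 N1-(3-oxododecanoyl)-N4,N9-di-Boc-spermine trifluoroacetate (N12 ammonium salt)
Conditions: CF3CO2H (3 equiv, about 1% v/v), Et3SiH (3 equiv), CH2Cl2, 0 °C; toluene co-evaporation below 25 °C, hexane trituration
Reagents that add atoms: trifluoroacetic acid, OC(=O)C(F)(F)F
Why: Acidolysis of an N-trityl amine proceeds in dilute acid that leaves Boc intact, the silane reduces the trityl cation irreversibly to triphenylmethane, and the amine is released as its ammonium salt, which cannot condense with the ketone.

Step 8
Reactants: 10 N1-(3-oxododecanoyl)-N4,N9-di-Boc-spermine trifluoroacetate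
Product: 12 di-tert-butyl (4R)-4-nonyl-2-oxo-1,5,9,14-tetraazacycloheptadecane-9,14-dicarboxylate, via Z-enamino lactam 11 (not isolated)
Conditions: NaOAc (1.0 equiv), AcOH (0.5 equiv), 4 Å MS, CF3CH2OH (2 mM), 50 °C; then [Rh(cod)Cl]2 (5 mol%), the Josiphos ligand 1-[2-(diphenylphosphino)ferrocenyl]ethyldi-tert-butylphosphine (11 mol%, used as whichever enantiomer delivers 4R), H2 (20 bar), 50 °C; NaHCO3 work-up
Reagents that add atoms: none
Why: Proposed new method: sodium acetate frees the amine of 10 into an acetic acid buffer, N5 adds reversibly to the C4 ketone and water is lost to give the hydrogen-bonded Z vinylogous urea 11, whose imine tautomer chelates rhodium through N5 and the C2 carbonyl and takes up H2 irreversibly. The closest known reactions are the rhodium–Josiphos hydrogenation of unprotected primary Z β-enamino amides and esters and the iridium-catalysed direct asymmetric reductive amination of ketones with primary alkylamines, neither of which has been shown on an N-alkyl enamine held in a macrocycle. The 17-membered ring closes by 17-exo-trig attack of N5 on the C4 carbonyl followed by dehydration, under thermodynamic control. The C4 stereocentre is set by the chiral diphosphine alone (catalyst control), with the face chosen by the ligand enantiomer. The step needs ring-over-oligomer selectivity, secured by the 2 mM dilution and by letting the reversible condensation settle before H2 is admitted; it needs Z geometry, secured by the N5–H to C2=O hydrogen bond; and it needs reaction at N5 only, secured by the Boc groups on N9 and N14, which also keep those nitrogens off the metal.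

Step 9
Reactants: 12 di-tert-butyl (4R)-4-nonyl-2-oxo-1,5,9,14-tetraazacycloheptadecane-9,14-dicarboxylate
Product: 13 (4R)-4-nonyl-1,5,9,14-tetraazacycloheptadecan-2-one
Conditions: CF3CO2H/CH2Cl2 (1:1), rt; then 2 M NaOH, CHCl3/iPrOH extraction
Reagents that add atoms: none
Why: Acidolysis of both tert-butyl carbamates releases isobutene and CO2 without affecting the lactam or the C4 stereocentre, which has no pathway for epimerisation in acid, and the basic work-up gives the free base.

**Compound list**

1 | spermine | NCCCNCCCCNCCCN | starting material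
2 | N1,N12-bis(trifluoroacetyl)spermine | FC(F)(F)C(=O)NCCCNCCCCNCCCNC(=O)C(F)(F)F | intermediate
3 | N4,N9-di-Boc-N1,N12-bis(trifluoroacetyl)spermine | FC(F)(F)C(=O)NCCCN(C(=O)OC(C)(C)C)CCCCN(C(=O)OC(C)(C)C)CCCNC(=O)C(F)(F)F | intermediate
4 | N4,N9-di-Boc-spermine | NCCCN(C(=O)OC(C)(C)C)CCCCN(C(=O)OC(C)(C)C)CCCN | intermediate
5 | N4,N9-di-Boc-N12-tritylspermine | NCCCN(C(=O)OC(C)(C)C)CCCCN(C(=O)OC(C)(C)C)CCCNC(c1ccccc1)(c1ccccc1)c1ccccc1 | intermediate
6 | decanoyl chloride | CCCCCCCCCC(=O)Cl | starting material
7 | Meldrum's acid (2,2-dimethyl-1,3-dioxane-4,6-dione) | CC1(C)OC(=O)CC(=O)O1 | starting material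
8 | 5-(1-hydroxydecylidene)-2,2-dimethyl-1,3-dioxane-4,6-dione | CCCCCCCCCC(O)=C1C(=O)OC(C)(C)OC1=O | intermediate
9 | N1-(3-oxododecanoyl)-N4,N9-di-Boc-N12-tritylspermine | CCCCCCCCCC(=O)CC(=O)NCCCN(C(=O)OC(C)(C)C)CCCCN(C(=O)OC(C)(C)C)CCCNC(c1ccccc1)(c1ccccc1)c1ccccc1 | intermediate
10 | N1-(3-oxododecanoyl)-N4,N9-di-Boc-spermine trifluoroacetate | CCCCCCCCCC(=O)CC(=O)NCCCN(C(=O)OC(C)(C)C)CCCCN(C(=O)OC(C)(C)C)CCCN.OC(=O)C(F)(F)F | intermediate
11 | di-tert-butyl (3Z)-4-nonyl-2-oxo-1,5,9,14-tetraazacycloheptadec-3-ene-9,14-dicarboxylate | CCCCCCCCC/C1=C/C(=O)NCCCN(C(=O)OC(C)(C)C)CCCCN(C(=O)OC(C)(C)C)CCCN1 | intermediate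
12 | di-tert-butyl (4R)-4-nonyl-2-oxo-1,5,9,14-tetraazacycloheptadecane-9,14-dicarboxylate | CCCCCCCCC[C@@H]1CC(=O)NCCCN(C(=O)OC(C)(C)C)CCCCN(C(=O)OC(C)(C)C)CCCN1 | intermediate
13 | (4R)-4-nonyl-1,5,9,14-tetraazacycloheptadecan-2-one | CCCCCCCCC[C@@H]1CC(=O)NCCCNCCCCNCCCN1 | target

**Step count**

Total steps: 9. Longest linear sequence: 8 (steps 1–4 and 6–9 from spermine; step 5 is a one-step side branch).

**Steps most likely to fail**

1. Step 8 (the proposed new method). Oligomeric enamines may be hydrogenated in competition with the ring, turnover may be slow at 2 mM or inhibited by the basic amine product, and facial selectivity on the macrocyclic N-alkyl enamine may be poor. The fallback sets out from 10 and comes back at 12, and it separates ring closure from reduction using known reactions. Salt 10 is condensed without catalyst (NaOAc, AcOH, 4 Å MS, CF3CH2OH, 2 mM, 50 °C) and the Z-enamino lactam 11 is isolated. Compound 11 is reduced with NaBH(OAc)3 in AcOH/MeCN at 0 °C, the standard hydride reduction of β-enamino amides through the iminium tautomer, to give racemic di-tert-butyl 4-nonyl-2-oxo-1,5,9,14-tetraazacycloheptadecane-9,14-dicarboxylate F1. F1 is resolved by preparative chromatography on a chiral stationary phase, which should return the (4R) enantiomer 12 and set aside di-tert-butyl (4S)-4-nonyl-2-oxo-1,5,9,14-tetraazacycloheptadecane-9,14-dicarboxylate F2.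

2. Step 7. Partial loss of Boc may occur as the acid concentrates, trityl capture may be incomplete, or the freed amine may start to condense during isolation. The fallback sets out from 4 and comes back at 10, and it unmasks the amine by hydrogenolysis instead of acidolysis. Diamine 4 (3 equiv) is treated with N-(benzyloxycarbonyloxy)succinimide (1 equiv, CH2Cl2, 0 °C) to give N4,N9-di-Boc-N12-(benzyloxycarbonyl)spermine F3. F3 is acylated with 8 (Et3N, MeCN, reflux) to give N1-(3-oxododecanoyl)-N4,N9-di-Boc-N12-(benzyloxycarbonyl)spermine F4. Hydrogenolysis of F4 (H2 at 1 atm, Pd/C, MeOH, rt) with CF3CO2H (1.0 equiv) present protonates the amine as it is freed and should deliver salt 10 directly.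

3. Step 6. The amine may add to the acyl carbon of 8 to give a stable enamine adduct instead of trapping the acylketene, and the trityl group may be lost on heating with the acidic enol. The fallback sets out from 5 and comes back at 9, and it replaces acylketene trapping by amide coupling and oxidation. Amine 5 is coupled with racemic 3-hydroxydodecanoic acid (CCCCCCCCCC(O)CC(=O)O; N,N'-diisopropylcarbodiimide, HOBt, CH2Cl2, rt) to give N1-(3-hydroxydodecanoyl)-N4,N9-di-Boc-N12-tritylspermine F5. Oxidation of the secondary alcohol of F5 with Dess–Martin periodinane (pyridine, CH2Cl2, 0 °C → rt) should give β-keto amide 9.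

**Further compounds**

F1 | step 8 | racemic di-tert-butyl 4-nonyl-2-oxo-1,5,9,14-tetraazacycloheptadecane-9,14-dicarboxylate | CCCCCCCCCC1CC(=O)NCCCN(C(=O)OC(C)(C)C)CCCCN(C(=O)OC(C)(C)C)CCCN1
F2 | step 8 | di-tert-butyl (4S)-4-nonyl-2-oxo-1,5,9,14-tetraazacycloheptadecane-9,14-dicarboxylate | CCCCCCCCC[C@H]1CC(=O)NCCCN(C(=O)OC(C)(C)C)CCCCN(C(=O)OC(C)(C)C)CCCN1
F3 | step 7 | N4,N9-di-Boc-N12-(benzyloxycarbonyl)spermine | NCCCN(C(=O)OC(C)(C)C)CCCCN(C(=O)OC(C)(C)C)CCCNC(=O)OCc1ccccc1
F4 | step 7 | N1-(3-oxododecanoyl)-N4,N9-di-Boc-N12-(benzyloxycarbonyl)spermine | CCCCCCCCCC(=O)CC(=O)NCCCN(C(=O)OC(C)(C)C)CCCCN(C(=O)OC(C)(C)C)CCCNC(=O)OCc1ccccc1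
F5 | step 6 | N1-(3-hydroxydodecanoyl)-N4,N9-di-Boc-N12-tritylspermine | CCCCCCCCCC(O)CC(=O)NCCCN(C(=O)OC(C)(C)C)CCCCN(C(=O)OC(C)(C)C)CCCNC(c1ccccc1)(c1ccccc1)c1ccccc1
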